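**Retrosynthetic overview**

1. Labels: ring A with C7–C8–C9 and ring B (C1'–C6') with C7'–C8'–C9' form the furofuran (rings C7–O–C9'–C8'–C8 and C7'–O–C9–C8–C8', both aryl groups endo); ring C with C7''–C8''–C9'' is joined to ring B through the ring O4'–C7''–C8''–C5'–C4'.
2. The strategy rests on that last ring: H7'' and H8'' are cis, and C7'' is a benzylic ether carbon in 1,5-relation to C8''. C7''–C8'' is therefore cut to a C5' aryldiazoacetate whose carbene inserts into the O4'–CH2 bond of a vanillyl ether.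
3. The furofuran is cut at C7'–C8' and C7'–O into the ring B dimethyl acetal 12 and the cis-dihydrofuryl alcohol 26 (oxocarbenium/enol ether union, then removal of the C9' methoxy group). Alcohol 26 comes from an oxazolidinone anti-aldol of silylated vanillin with a pent-4-enoyl imide, alkene cleavage and dehydration.
4. Order of ring formation: dihydrobenzofuran ring (step 7); dihydrofuran ring C7–O–C9'–C8'–C8 (steps 14 and 15); second tetrahydrofuran ring C7'–O–C9–C8–C8' (step 17); then acetal reduction and desilylation.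

Key step: step 7

Assumption: in the known cis-selective cyclisations of 2-(benzyloxy)phenyl diazoacetates the (S)-tert-leucinate dirhodium catalyst is taken to give the (2R,3S) ester, so the (2S,3R) ester needed here is made with the (R)-configured catalyst Rh2(R-PTTL)4, dirhodium tetrakis[N-phthaloyl-(R)-tert-leucinate] (from (R)-tert-leucine); should a trial run show the opposite sense, the antipodal catalyst is used in the same step.

**Ring B / ring C fragment**

Step 1
Reactants: 1 vanillin
Product: 2 3-methoxy-4-(triisopropylsilyloxy)benzaldehyde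
Conditions: i-Pr3SiCl, imidazole, DMF, rt
Reagents that add atoms: triisopropylsilyl chloride, CC(C)[Si](Cl)(C(C)C)C(C)C
Why: Silyl ether formation on the acidic phenol is routine, and the triisopropylsilyl group is preferred to a tert-butyldimethylsilyl group because it withstands the carbonate, amine and hydride reagents used later.

Step 2
Reactants: 2 3-methoxy-4-(triisopropylsilyloxy)benzaldehyde
Product: 3 [3-methoxy-4-(triisopropylsilyloxy)phenyl]methanol
Conditions: NaBH4, MeOH, 0 °C
Reagents that add atoms: none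
Why: Borohydride reduction of an aromatic aldehyde leaves the aryl silyl ether untouched.

Step 3
Reactants: 3 [3-methoxy-4-(triisopropylsilyloxy)phenyl]methanol
Product: 4 4-(bromomethyl)-2-methoxyphenyl triisopropylsilyl ether
Conditions: CBr4, PPh3, CH2Cl2, 0 °C; used without storage
Reagents that add atoms: carbon tetrabromide, BrC(Br)(Br)Br
Why: The Appel reaction converts the benzylic alcohol into the bromide under neutral conditions that the electron-rich, acid-sensitive benzyl system tolerates.

Step 4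
Reactants: 4 4-(bromomethyl)-2-methoxyphenyl triisopropylsilyl ether, 5 5-iodovanillin
Product: 6 3-iodo-5-methoxy-4-{[3-methoxy-4-(triisopropylsilyloxy)benzyl]oxy}benzaldehyde
Conditions: K2CO3, DMF, rt
Reagents that add atoms: none
Why: Williamson ether synthesis, in which the acidic phenol of 5 is deprotonated by carbonate and displaces the reactive benzylic bromide, placing the future C7'' on O4'.

Step 5
Reactants: 6 3-iodo-5-methoxy-4-{[3-methoxy-4-(triisopropylsilyloxy)benzyl]oxy}benzaldehyde
Product: 7 5-(dimethoxymethyl)-1-iodo-3-methoxy-2-{[3-methoxy-4-(triisopropylsilyloxy)benzyl]oxy}benzene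
Conditions: HC(OMe)3, PPTS (catalytic), MeOH, rt; Et3N quench
Reagents that add atoms: trimethyl orthoformate, COC(OC)OC
Why: Acid-catalysed acetalisation driven by the orthoformate masks C7' against the diazo ester and the carbene, and the same dimethyl acetal later serves as the electrophile of step 17.

Step 6
Reactants: 7 5-(dimethoxymethyl)-1-iodo-3-methoxy-2-{[3-methoxy-4-(triisopropylsilyloxy)benzyl]oxy}benzene, 8 ethyl diazoacetate
Product: 9 ethyl 2-diazo-2-[5-(dimethoxymethyl)-3-methoxy-2-{[3-methoxy-4-(triisopropylsilyloxy)benzyl]oxy}phenyl]acetate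
Conditions: Pd(PPh3)4 (5 mol %), Ag2CO3 (0.5 equiv), Et3N, toluene, rt
Reagents that add atoms: none
Why: Palladium-catalysed cross-coupling of an aryl iodide with ethyl diazoacetate, in which oxidative addition of C5'–I to zerovalent palladium, transfer of the amine/silver-activated diazo carbon and reductive elimination at room temperature outrun loss of N2, so the diazo group is retained.

Step 7
Reactants: 9 ethyl 2-diazo-2-[5-(dimethoxymethyl)-3-methoxy-2-{[3-methoxy-4-(triisopropylsilyloxy)benzyl]oxy}phenyl]acetate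
Product: 10 ethyl (2S,3R)-5-(dimethoxymethyl)-7-methoxy-2-[3-methoxy-4-(triisopropylsilyloxy)phenyl]-2,3-dihydro-1-benzofuran-3-carboxylate (cis)
Conditions: Rh2(R-PTTL)4 (1 mol %), toluene, −60 °C, slow addition of 9
Reagents that add atoms: none
Why: The dirhodium carboxylate takes N2 from 9 and gives a rhodium-bound donor/acceptor carbene at C8'', which is selective enough at −60 °C that dimerisation and ylide formation should stay slow. The carbene carbon then accepts a hydrogen from the O4'–CH2 group and bonds to that carbon in one asynchronous three-centre event, the intramolecular 1,5 C–H insertion known for 2-(benzyloxy)phenyl diazoacetates under chiral dirhodium carboxylates, which gives cis-2-aryl-2,3-dihydrobenzofuran-3-carboxylates. The ring O4'–C7''–C8''–C5'–C4' is closed by C7''–C8'' bond formation in a 1,5 mode (carbene carbon, C5', C4', O4' and C7'' form the five-membered ring), and no other closure competes because the methoxy, acetal and silyl C–H bonds cannot reach the carbene. Both new stereocentres are set by the catalyst: its phthalimido-walled pocket selects one enantiotopic benzylic hydrogen (C7'', S) and holds ester and aryl group on the same side when the C–C bond forms (C8'', R as the ester), giving the kinetic cis product. The step needs site selectivity, cis selectivity and enantioselectivity; the first comes from the substrate (a single benzylic ether C–H in 1,5-relation, made hydridic by O4' and electron-rich ring C), the other two from the catalyst under cold, base-free conditions that leave the acidic C8''–H unepimerised.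

Step 8
Reactants: 10 ethyl (2S,3R)-5-(dimethoxymethyl)-7-methoxy-2-[3-methoxy-4-(triisopropylsilyloxy)phenyl]-2,3-dihydro-1-benzofuran-3-carboxylate
Product: 11 [(2S,3S)-5-(dimethoxymethyl)-7-methoxy-2-[3-methoxy-4-(triisopropylsilyloxy)phenyl]-2,3-dihydro-1-benzofuran-3-yl]methanol
Conditions: i-Bu2AlH (3 equiv), CH2Cl2, −78 to −40 °C; aqueous potassium sodium tartrate
Reagents that add atoms: none
Why: Ester reduction with a Lewis-acidic, non-basic aluminium hydride at low temperature takes C9'' to the alcohol before any base can epimerise C8'', which is no longer acidic afterwards (the descriptor changes from R to S only through the priority change).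

Step 9
Reactants: 11 [(2S,3S)-5-(dimethoxymethyl)-7-methoxy-2-[3-methoxy-4-(triisopropylsilyloxy)phenyl]-2,3-dihydro-1-benzofuran-3-yl]methanol
Product: 12 tert-butyldimethylsilyl ether of 11 at C9''
Conditions: t-BuMe2SiCl, imidazole, CH2Cl2, rt
Reagents that add atoms: tert-butyldimethylsilyl chloride, CC(C)(C)[Si](C)(C)Cl
Why: Silylation of the primary alcohol keeps the C9'' hydroxyl out of the acetal exchange of step 17 and leaves the dimethyl acetal intact.

**Ring A dihydrofuran fragment**

Step 10
Reactants: 13 pent-4-enoic acid, 14 (S)-4-benzyloxazolidin-2-one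
Product: 16 (S)-4-benzyl-3-(pent-4-enoyl)oxazolidin-2-one, via mixed pivalic anhydride 15 (not isolated)
Conditions: t-BuCOCl, Et3N, THF, −20 °C; then LiCl, 14, rt
Reagents that add atoms: none
Why: N-acylation of the oxazolidinone through the mixed anhydride, which is attacked at the less hindered pentenoyl carbonyl under lithium chloride/amine activation.

Step 11
Reactants: 16 (S)-4-benzyl-3-(pent-4-enoyl)oxazolidin-2-one, 2 3-methoxy-4-(triisopropylsilyloxy)benzaldehyde
Product: 18 (S)-4-benzyl-3-[(2R)-2-{(S)-hydroxy[3-methoxy-4-(triisopropylsilyloxy)phenyl]methyl}pent-4-enoyl]oxazolidin-2-one, via aldol trimethylsilyl ether 17 (not isolated)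
Conditions: MgCl2 (20 mol %), Et3N, Me3SiCl, EtOAc, rt; then CF3CO2H, MeOH, 0 °C
Reagents that add atoms: none
Why: Evans magnesium halide-catalysed anti-aldol reaction, in which the chelated (Z)-magnesium enolate adds to the non-enolisable aldehyde through a boat-like transition state on the face away from the benzyl group, setting C8 (2R) and C7 (S) in the anti relation while silylation of the aldolate turns the catalyst over.

Step 12
Reactants: 18 (S)-4-benzyl-3-[(2R)-2-{(S)-hydroxy[3-methoxy-4-(triisopropylsilyloxy)phenyl]methyl}pent-4-enoyl]oxazolidin-2-one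
Product: 19 (1S,2S)-1-[3-methoxy-4-(triisopropylsilyloxy)phenyl]-2-(prop-2-enyl)propane-1,3-diol
Conditions: LiBH4, MeOH (1 equiv), THF, 0 °C
Reagents that add atoms: none
Why: Reductive cleavage of the N-acyl oxazolidinone by borohydride attack on the exocyclic carbonyl gives the 1,3-diol and returns the auxiliary without retro-aldol, so C8 ceases to be epimerisable.

Step 13
Reactants: 19 (1S,2S)-1-[3-methoxy-4-(triisopropylsilyloxy)phenyl]-2-(prop-2-enyl)propane-1,3-diol
Product: 20 (2S)-2-{(S)-hydroxy[3-methoxy-4-(triisopropylsilyloxy)phenyl]methyl}pent-4-enyl pivalate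
Conditions: t-BuCOCl, pyridine, CH2Cl2, 0 °C
Reagents that add atoms: pivaloyl chloride, CC(C)(C)C(=O)Cl
Why: Selective acylation of the primary hydroxyl by the bulky acid chloride leaves the secondary benzylic C7–OH as the only hydroxyl able to form the lactol.

Step 14
Reactants: 20 (2S)-2-{(S)-hydroxy[3-methoxy-4-(triisopropylsilyloxy)phenyl]methyl}pent-4-enyl pivalate
Product: 23 [(2S,3S)-5-hydroxy-2-[3-methoxy-4-(triisopropylsilyloxy)phenyl]tetrahydrofuran-3-yl]methyl pivalate (lactol; C9' epimers), via vicinal diol 21 (not isolated), via hydroxy aldehyde 22 (not isolated)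
Conditions: K2OsO4·2H2O (2 mol %), NaIO4, 2,6-lutidine, dioxane–H2O, rt
Reagents that add atoms: sodium periodate, [Na+].[O-]I(=O)(=O)=O
Why: Lemieux–Johnson oxidation (osmium-catalysed dihydroxylation, then periodate glycol cleavage) cuts the terminal alkene while sparing the electron-rich arene, and the aldehyde is captured by C7–OH as the five-membered lactol.

Step 15
Reactants: 23 [(2S,3S)-5-hydroxy-2-[3-methoxy-4-(triisopropylsilyloxy)phenyl]tetrahydrofuran-3-yl]methyl pivalate
Product: 25 [(2S,3S)-2-[3-methoxy-4-(triisopropylsilyloxy)phenyl]-2,3-dihydrofuran-3-yl]methyl pivalate, via anomeric mesylate 24 (not isolated)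
Conditions: MeSO2Cl, Et3N (excess), CH2Cl2, −40 °C to reflux
Reagents that add atoms: none
Why: Lactol dehydration by mesylation and elimination, in which the anomeric mesylate ionises to the oxocarbenium ion and triethylamine removes a C8' proton to give the enol ether under basic conditions that leave C7 and C8 untouched.

Step 16
Reactants: 25 [(2S,3S)-2-[3-methoxy-4-(triisopropylsilyloxy)phenyl]-2,3-dihydrofuran-3-yl]methyl pivalate
Product: 26 [(2S,3S)-2-[3-methoxy-4-(triisopropylsilyloxy)phenyl]-2,3-dihydrofuran-3-yl]methanol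
Conditions: i-Bu2AlH, CH2Cl2, −78 °C; aqueous potassium sodium tartrate
Reagents that add atoms: none
Why: Reductive ester cleavage with the aluminium hydride is neither acidic nor strongly basic, so the enol ether, the benzylic C7–O bond and the aryl silyl ether survive.

**Union and endgame**

Step 17
Reactants: 26 [(2S,3S)-2-[3-methoxy-4-(triisopropylsilyloxy)phenyl]-2,3-dihydrofuran-3-yl]methanol, 12 tert-butyldimethylsilyl ether of 11 at C9''
Product: 28 endo,endo-furofuranyl C9' methyl acetal carrying both triisopropylsilyl ethers and the C9'' tert-butyldimethylsilyl ether (C9' epimers), via mixed methyl acetal 27 (not isolated)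
Conditions: Me3SiOTf (0.2 equiv), CH2Cl2, −78 to −40 °C; Et3N quench at low temperature
Reagents that add atoms: none
Why: Acetal exchange followed by a Prins-type oxocarbenium/enol ether cyclisation, in which the (E)-oxocarbenium ion at C7' is attacked by C8' on the face carrying the CH2O tether (cis ring fusion, C8'), the ring B aryl group ends endo under kinetic control as is known for cis-2-aryl-2,3-dihydrofuryl alcohols with aryl aldehyde acetals (C7'), and methanol traps the resulting C9' cation.

Step 18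
Reactants: 28 endo,endo-furofuranyl C9' methyl acetal
Product: 29 (7S,8S,7'S,8'S,7''S,8''S)-tris-silyl ether of the target (ring A and ring C O-triisopropylsilyl; C9'' O-tert-butyldimethylsilyl)
Conditions: Et3SiH, BF3·OEt2, CH2Cl2, −78 °C; NaHCO3 quench at −78 °C
Reagents that add atoms: none
Why: Ionic hydrogenation of the only acetal in the molecule, whose C9' oxocarbenium ion is reduced by the silane to a methylene group (no stereocentre at stake), while at −78 °C the benzylic ether bonds at C7, C7' and C7'' should ionise far more slowly than the acetal.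

Step 19
Reactants: 29 tris-silyl ether of the target
Product: 30 CNP0303197.1
Conditions: Bu4NF (3.5 equiv), AcOH (3.5 equiv), THF, 0 °C to rt
Reagents that add atoms: none
Why: Fluoride-induced desilylation removes the two aryl and the one alkyl silyl ether in one operation, and the acetic acid buffer keeps the phenols protonated so that quinone-methide-type opening of the benzylic ethers is avoided.

**Compound list**

1 | vanillin (4-hydroxy-3-methoxybenzaldehyde) | COc1cc(C=O)ccc1O | starting material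
2 | 3-methoxy-4-(triisopropylsilyloxy)benzaldehyde | COc1cc(C=O)ccc1O[Si](C(C)C)(C(C)C)C(C)C | intermediate
3 | [3-methoxy-4-(triisopropylsilyloxy)phenyl]methanol | COc1cc(CO)ccc1O[Si](C(C)C)(C(C)C)C(C)C | intermediate
4 | 4-(bromomethyl)-2-methoxyphenyl triisopropylsilyl ether | COc1cc(CBr)ccc1O[Si](C(C)C)(C(C)C)C(C)C | intermediate
5 | 5-iodovanillin (4-hydroxy-3-iodo-5-methoxybenzaldehyde) | COc1cc(C=O)cc(I)c1O | starting material
6 | 3-iodo-5-methoxy-4-{[3-methoxy-4-(triisopropylsilyloxy)benzyl]oxy}benzaldehyde | COc1cc(C=O)cc(I)c1OCc1ccc(O[Si](C(C)C)(C(C)C)C(C)C)c(OC)c1 | intermediate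
7 | 5-(dimethoxymethyl)-1-iodo-3-methoxy-2-{[3-methoxy-4-(triisopropylsilyloxy)benzyl]oxy}benzene | COC(OC)c1cc(OC)c(OCc2ccc(O[Si](C(C)C)(C(C)C)C(C)C)c(OC)c2)c(I)c1 | intermediate
8 | ethyl diazoacetate | CCOC(=O)C=[N+]=[N-] | starting material
9 | ethyl 2-diazo-2-[5-(dimethoxymethyl)-3-methoxy-2-{[3-methoxy-4-(triisopropylsilyloxy)benzyl]oxy}phenyl]acetate | CCOC(=O)C(=[N+]=[N-])c1cc(C(OC)OC)cc(OC)c1OCc1ccc(O[Si](C(C)C)(C(C)C)C(C)C)c(OC)c1 | intermediate (key-step precursor)
10 | ethyl (2S,3R)-5-(dimethoxymethyl)-7-methoxy-2-[3-methoxy-4-(triisopropylsilyloxy)phenyl]-2,3-dihydro-1-benzofuran-3-carboxylate | COC(OC)c1cc(OC)c2c(c1)[C@@H](C(=O)OCC)[C@@H](c1ccc(O[Si](C(C)C)(C(C)C)C(C)C)c(OC)c1)O2 | intermediate (key-step product)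
11 | [(2S,3S)-5-(dimethoxymethyl)-7-methoxy-2-[3-methoxy-4-(triisopropylsilyloxy)phenyl]-2,3-dihydro-1-benzofuran-3-yl]methanol | COC(OC)c1cc(OC)c2c(c1)[C@@H](CO)[C@@H](c1ccc(O[Si](C(C)C)(C(C)C)C(C)C)c(OC)c1)O2 | intermediate
12 | C9'' tert-butyldimethylsilyl ether of 11 | COC(OC)c1cc(OC)c2c(c1)[C@@H](CO[Si](C)(C)C(C)(C)C)[C@@H](c1ccc(O[Si](C(C)C)(C(C)C)C(C)C)c(OC)c1)O2 | intermediate
13 | pent-4-enoic acid | C=CCCC(=O)O | starting material
14 | (S)-4-benzyloxazolidin-2-one | O=C1N[C@@H](Cc2ccccc2)CO1 | starting material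
15 | pent-4-enoic pivalic anhydride | C=CCCC(=O)OC(=O)C(C)(C)C | intermediate (not isolated)
16 | (S)-4-benzyl-3-(pent-4-enoyl)oxazolidin-2-one | C=CCCC(=O)N1[C@@H](Cc2ccccc2)COC1=O | intermediate
17 | trimethylsilyl ether of aldol adduct 18 | COc1cc([C@@H](O[Si](C)(C)C)[C@@H](CC=C)C(=O)N2[C@@H](Cc3ccccc3)COC2=O)ccc1O[Si](C(C)C)(C(C)C)C(C)C | intermediate (not isolated)
18 | (S)-4-benzyl-3-[(2R)-2-{(S)-hydroxy[3-methoxy-4-(triisopropylsilyloxy)phenyl]methyl}pent-4-enoyl]oxazolidin-2-one | COc1cc([C@@H](O)[C@@H](CC=C)C(=O)N2[C@@H](Cc3ccccc3)COC2=O)ccc1O[Si](C(C)C)(C(C)C)C(C)C | intermediate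
19 | (1S,2S)-1-[3-methoxy-4-(triisopropylsilyloxy)phenyl]-2-(prop-2-enyl)propane-1,3-diol | COc1cc([C@@H](O)[C@@H](CC=C)CO)ccc1O[Si](C(C)C)(C(C)C)C(C)C | intermediate
20 | (2S)-2-{(S)-hydroxy[3-methoxy-4-(triisopropylsilyloxy)phenyl]methyl}pent-4-enyl pivalate | COc1cc([C@@H](O)[C@@H](CC=C)COC(=O)C(C)(C)C)ccc1O[Si](C(C)C)(C(C)C)C(C)C | intermediate
21 | (2S)-4,5-dihydroxy-2-{(S)-hydroxy[3-methoxy-4-(triisopropylsilyloxy)phenyl]methyl}pentyl pivalate (C4 epimers) | COc1cc([C@@H](O)[C@@H](CC(O)CO)COC(=O)C(C)(C)C)ccc1O[Si](C(C)C)(C(C)C)C(C)C | intermediate (not isolated)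
22 | (2S)-2-{(S)-hydroxy[3-methoxy-4-(triisopropylsilyloxy)phenyl]methyl}-4-oxobutyl pivalate | COc1cc([C@@H](O)[C@@H](CC=O)COC(=O)C(C)(C)C)ccc1O[Si](C(C)C)(C(C)C)C(C)C | intermediate (not isolated)
23 | [(2S,3S)-5-hydroxy-2-[3-methoxy-4-(triisopropylsilyloxy)phenyl]tetrahydrofuran-3-yl]methyl pivalate (anomers) | COc1cc([C@H]2OC(O)C[C@H]2COC(=O)C(C)(C)C)ccc1O[Si](C(C)C)(C(C)C)C(C)C | intermediate
24 | anomeric methanesulfonate of 23 | COc1cc([C@H]2OC(OS(C)(=O)=O)C[C@H]2COC(=O)C(C)(C)C)ccc1O[Si](C(C)C)(C(C)C)C(C)C | intermediate (not isolated)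
25 | [(2S,3S)-2-[3-methoxy-4-(triisopropylsilyloxy)phenyl]-2,3-dihydrofuran-3-yl]methyl pivalate | COc1cc([C@H]2OC=C[C@H]2COC(=O)C(C)(C)C)ccc1O[Si](C(C)C)(C(C)C)C(C)C | intermediate
26 | [(2S,3S)-2-[3-methoxy-4-(triisopropylsilyloxy)phenyl]-2,3-dihydrofuran-3-yl]methanol | COc1cc([C@H]2OC=C[C@H]2CO)ccc1O[Si](C(C)C)(C(C)C)C(C)C | intermediate
27 | mixed methyl acetal of the ring B aldehyde with the C9 hydroxyl of 26 (C7' epimers) | COc1cc([C@H]2OC=C[C@H]2COC(OC)c2cc(OC)c3c(c2)[C@@H](CO[Si](C)(C)C(C)(C)C)[C@@H](c2ccc(O[Si](C(C)C)(C(C)C)C(C)C)c(OC)c2)O3)ccc1O[Si](C(C)C)(C(C)C)C(C)C | intermediate (not isolated)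
28 | endo,endo-furofuranyl C9' methyl acetal, tris-silyl ether (configuration of 29 at C7, C8, C7', C8', C7'', C8''; C9' epimers) | COc1cc([C@H]2OC(OC)[C@@H]3[C@H]2CO[C@@H]3c2cc(OC)c3c(c2)[C@@H](CO[Si](C)(C)C(C)(C)C)[C@@H](c2ccc(O[Si](C(C)C)(C(C)C)C(C)C)c(OC)c2)O3)ccc1O[Si](C(C)C)(C(C)C)C(C)C | intermediate
29 | (7S,8S,7'S,8'S,7''S,8''S)-tris-silyl ether of the target | COc1cc([C@H]2OC[C@@H]3[C@H]2CO[C@@H]3c2cc(OC)c3c(c2)[C@@H](CO[Si](C)(C)C(C)(C)C)[C@@H](c2ccc(O[Si](C(C)C)(C(C)C)C(C)C)c(OC)c2)O3)ccc1O[Si](C(C)C)(C(C)C)C(C)C | intermediate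
30 | CNP0303197.1, 4-[(1S,3aS,4S,6aS)-4-[(2S,3S)-2-(4-hydroxy-3-methoxyphenyl)-3-(hydroxymethyl)-7-methoxy-2,3-dihydro-1-benzofuran-5-yl]tetrahydro-1H,3H-furo[3,4-c]furan-1-yl]-2-methoxyphenol | COc1cc([C@H]2OC[C@@H]3[C@H]2CO[C@@H]3c2cc(OC)c3c(c2)[C@@H](CO)[C@@H](c2ccc(O)c(OC)c2)O3)ccc1O | target

**Step count**

Total step count: 19. Longest linear sequence: 12 steps (steps 1–9, then 17–19, from vanillin); steps 10–16 run in parallel and draw compound 2 from step 1.

**Steps most likely to fail**

Step 7. On the electron-rich vanillyl ether, hydride transfer may run ahead of C–C bond formation. The ion-pair-like intermediate can then rotate before it collapses, which would erode both cis selectivity and enantioselectivity. The methoxy group flanking O4' may also sit poorly in the catalyst pocket. The fallback sets out from 9 and comes back at 10, and it replaces catalyst control by resolution. Compound 9 is decomposed with the achiral, bulky dirhodium tetrakis(triphenylacetate), Rh2(O2CCPh3)4, in CH2Cl2 at −40 °C, which should still favour the cis ester. This gives 10 as a racemate with its enantiomer, ethyl (2R,3S)-5-(dimethoxymethyl)-7-methoxy-2-[3-methoxy-4-(triisopropylsilyloxy)phenyl]-2,3-dihydro-1-benzofuran-3-carboxylate F1. The two are separated by preparative chromatography on a chiral stationary phase (cellulose tris(3,5-dimethylphenylcarbamate)), and 10 re-enters at step 8.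

Step 17. Under the silyl triflate the benzylic C–O bonds (the new C7'–O bond and the C7–O bond of the dihydrofuran) may ionise reversibly, so that an aryl group drifts from the endo to the more stable exo position. The enol ether may also be protonated before the oxocarbenium ion captures it. The fallback sets out from 12 and 26 and comes back at 29; it forms C7'–C8' by a second carbene C–H insertion instead of an oxocarbenium cyclisation.
- Acetal 12 is hydrolysed (PPTS, acetone–H2O) to the ring B aldehyde F2, reduced (NaBH4, MeOH) to the benzylic alcohol F3 and converted (CBr4, PPh3, CH2Cl2) into the benzylic bromide F4.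
- Bromide F4 alkylates the sodium alkoxide of 26 (NaH, THF, 0 °C) to give the benzyl ether F5.
- Oxidation of the cyclic enol ether with pyridinium chlorochromate (C5H5NH[CrO3Cl], NaOAc, CH2Cl2) gives the cis-disubstituted γ-lactone F6.
- Detrifluoroacetylative diazo transfer follows: LiN(SiMe3)2 and CF3CO2CH2CF3 in THF at −78 °C give the α-trifluoroacetyl lactone F7, which is not isolated, and MeSO2N3 with Et3N in MeCN then gives the α-diazo lactone F8.
- Rh2(OAc)4 in CH2Cl2 should bring about 1,5 insertion of the C8' carbene into the O–CH2 bond at C7'. This closure is known for 3-diazo-4-(benzyloxymethyl)butyrolactones and gives the cis-fused furofuranone with the new aryl group endo, here the furofuranone F9.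
- Reduction with i-Bu2AlH at −78 °C gives the furofuran lactol F10, and Et3SiH with BF3·OEt2 at −78 °C removes the anomeric hydroxyl to give 29.

Step 6. Oxidative addition and transfer of the diazoacetate at the hindered, electron-rich ortho-alkoxy iodide may be slower than palladium-induced decomposition of ethyl diazoacetate, leaving the iodide unconsumed. The fallback sets out from 7 and comes back at 9; it builds the arylacetate first and introduces the diazo group afterwards. Negishi coupling of 7 with the Reformatsky reagent BrZnCH2CO2Et (Pd2(dba)3, XPhos, THF, 60 °C) gives the ethyl arylacetate F11. Regitz diazo transfer (4-acetamidobenzenesulfonyl azide, DBU, MeCN, 0 °C to rt) then gives 9; the triisopropylsilyl ether is expected to tolerate the amidine base.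

Further compounds
F1 | step 7 | ethyl (2R,3S)-5-(dimethoxymethyl)-7-methoxy-2-[3-methoxy-4-(triisopropylsilyloxy)phenyl]-2,3-dihydro-1-benzofuran-3-carboxylate (enantiomer of 10) | COC(OC)c1cc(OC)c2c(c1)[C@H](C(=O)OCC)[C@H](c1ccc(O[Si](C(C)C)(C(C)C)C(C)C)c(OC)c1)O2
F2 | step 17 | (2S,3S)-3-[(tert-butyldimethylsilyloxy)methyl]-7-methoxy-2-[3-methoxy-4-(triisopropylsilyloxy)phenyl]-2,3-dihydro-1-benzofuran-5-carbaldehyde | O=Cc1cc(OC)c2c(c1)[C@@H](CO[Si](C)(C)C(C)(C)C)[C@@H](c1ccc(O[Si](C(C)C)(C(C)C)C(C)C)c(OC)c1)O2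
F3 | step 17 | benzylic alcohol from F2 (5-hydroxymethyl compound) | OCc1cc(OC)c2c(c1)[C@@H](CO[Si](C)(C)C(C)(C)C)[C@@H](c1ccc(O[Si](C(C)C)(C(C)C)C(C)C)c(OC)c1)O2
F4 | step 17 | benzylic bromide from F3 (5-bromomethyl compound) | BrCc1cc(OC)c2c(c1)[C@@H](CO[Si](C)(C)C(C)(C)C)[C@@H](c1ccc(O[Si](C(C)C)(C(C)C)C(C)C)c(OC)c1)O2
F5 | step 17 | ether of 26 with the ring B benzyl group (C9–O–C7'H2) | COc1cc([C@H]2OC=C[C@H]2COCc2cc(OC)c3c(c2)[C@@H](CO[Si](C)(C)C(C)(C)C)[C@@H](c2ccc(O[Si](C(C)C)(C(C)C)C(C)C)c(OC)c2)O3)ccc1O[Si](C(C)C)(C(C)C)C(C)C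
F6 | step 17 | cis-γ-aryl-β-(benzyloxymethyl)-γ-butyrolactone from F5 (C9' lactone) | COc1cc([C@H]2OC(=O)C[C@H]2COCc2cc(OC)c3c(c2)[C@@H](CO[Si](C)(C)C(C)(C)C)[C@@H](c2ccc(O[Si](C(C)C)(C(C)C)C(C)C)c(OC)c2)O3)ccc1O[Si](C(C)C)(C(C)C)C(C)C
F7 | step 17 | α-trifluoroacetyl lactone from F6 (C8' epimers) | COc1cc([C@H]2OC(=O)C(C(=O)C(F)(F)F)[C@H]2COCc2cc(OC)c3c(c2)[C@@H](CO[Si](C)(C)C(C)(C)C)[C@@H](c2ccc(O[Si](C(C)C)(C(C)C)C(C)C)c(OC)c2)O3)ccc1O[Si](C(C)C)(C(C)C)C(C)C
F8 | step 17 | α-diazo lactone (diazo group on C8') | COc1cc([C@H]2OC(=O)C(=[N+]=[N-])[C@H]2COCc2cc(OC)c3c(c2)[C@@H](CO[Si](C)(C)C(C)(C)C)[C@@H](c2ccc(O[Si](C(C)C)(C(C)C)C(C)C)c(OC)c2)O3)ccc1O[Si](C(C)C)(C(C)C)C(C)C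
F9 | step 17 | endo,endo-furofuranone (C9' lactone of 29) | COc1cc([C@H]2OC(=O)[C@@H]3[C@H]2CO[C@@H]3c2cc(OC)c3c(c2)[C@@H](CO[Si](C)(C)C(C)(C)C)[C@@H](c2ccc(O[Si](C(C)C)(C(C)C)C(C)C)c(OC)c2)O3)ccc1O[Si](C(C)C)(C(C)C)C(C)C
F10 | step 17 | furofuran C9' lactol (C9' epimers) | COc1cc([C@H]2OC(O)[C@@H]3[C@H]2CO[C@@H]3c2cc(OC)c3c(c2)[C@@H](CO[Si](C)(C)C(C)(C)C)[C@@H](c2ccc(O[Si](C(C)C)(C(C)C)C(C)C)c(OC)c2)O3)ccc1O[Si](C(C)C)(C(C)C)C(C)C
F11 | step 6 | ethyl 2-[5-(dimethoxymethyl)-3-methoxy-2-{[3-methoxy-4-(triisopropylsilyloxy)benzyl]oxy}phenyl]acetate | CCOC(=O)Cc1cc(C(OC)OC)cc(OC)c1OCc1ccc(O[Si](C(C)C)(C(C)C)C(C)C)c(OC)c1
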